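**Retrosynthetic overview**

- The target is reached from its tris-MOM, mono-TBS protected flavanone by one acid deprotection; rings A and B are bought as benzene rings, and ring C is the only ring made and is closed last.
- Ring C is closed by forming the C3–C4 bond in an enantioselective intramolecular alkene hydroacylation of a 2-(1-arylethenyloxy)benzaldehyde, which also creates the C4 ketone and the C2 stereocentre.
- Enabling feature: in ring C the C4 carbonyl, the C3 methylene and the hydrogen-bearing C2 (carrying O1 and the ring B aryl) form the product pattern of a hydroacylation, so C2–C3 can be drawn back to the C=CH2 of an aryl 1-arylvinyl ether and C4 to a formyl group ortho to O1 on ring A.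
- The enol ether comes from an aryl ester (ring A phenol plus ring B benzoic acid) by methylenation, with the formyl group carried as a silylated CH2OH; ring A regiochemistry is fixed by ortho-iodination of the chelated phenol of 2,4,6-trihydroxybenzaldehyde, and the C8–C1'' bond is made by Negishi coupling.
- Side chain: C3'' comes from (S)-3-bromo-2-methylpropan-1-ol, C2'' from an Evans prenylation, and the derived primary iodide is the coupling handle.

Key step: step 18

Assumption: the enantiomer of DTBM-SEGPHOS is chosen to give the (2S) product in step 18; the sense of induction on this substrate class must be fixed on a model aldehyde (MOM = methoxymethyl, TBS = tert-butyldimethylsilyl; C1''–C4'' count from the ring A benzylic CH2 to CH2OH).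

**Route**

Step 1
Reactants: 1 2,4,6-trihydroxybenzaldehyde
Product: 2 2-hydroxy-4,6-bis(methoxymethoxy)benzaldehyde
Conditions: MOMCl (2.1 equiv), i-Pr2NEt, CH2Cl2, 0 °C to rt
Reagents that add atoms: chloromethyl methyl ether (MOMCl), COCCl
Why: O-alkylation of the two non-chelated phenols as MOM acetals, the third hydroxyl staying free because it is held in a hydrogen bond to the formyl group.

Step 2
Reactants: 2 2-hydroxy-4,6-bis(methoxymethoxy)benzaldehyde
Product: 3 2-hydroxy-3-iodo-4,6-bis(methoxymethoxy)benzaldehyde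
Conditions: N-iodosuccinimide (1.05 equiv), DMF, 0 °C, dark
Reagents that add atoms: N-iodosuccinimide, O=C1CCC(=O)N1I
Why: Electrophilic aromatic iodination, which should go ortho to the free chelated phenol at the less crowded open position (flanked by OH and OMOM, not by two OMOM groups), the carbon that becomes C8.

Step 3
Reactants: 3 2-hydroxy-3-iodo-4,6-bis(methoxymethoxy)benzaldehyde
Product: 4 2-(hydroxymethyl)-6-iodo-3,5-bis(methoxymethoxy)phenol
Conditions: NaBH4, THF/MeOH, 0 °C; pH 7 work-up, used crude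
Reagents that add atoms: none
Why: Borohydride reduction takes the future C4 to the alcohol level so that the later ester methylenation meets no competing carbonyl group.

Step 4
Reactants: 4 2-(hydroxymethyl)-6-iodo-3,5-bis(methoxymethoxy)phenol
Product: 5 2-{[(tert-butyldimethylsilyl)oxy]methyl}-6-iodo-3,5-bis(methoxymethoxy)phenol
Conditions: TBSCl (1.05 equiv), imidazole, CH2Cl2, 0 °C
Reagents that add atoms: tert-butyldimethylsilyl chloride, CC(C)(C)[Si](C)(C)Cl
Why: Silylation of the primary benzylic alcohol should outpace that of the doubly ortho-substituted phenol, which stays free for acylation.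

Step 5
Reactants: 6 methyl 4-hydroxy-2-methoxybenzoate
Product: 7 methyl 2-methoxy-4-(methoxymethoxy)benzoate
Conditions: MOMCl, i-Pr2NEt, CH2Cl2, 0 °C to rt
Reagents that add atoms: chloromethyl methyl ether (MOMCl), COCCl
Why: O-alkylation of the phenol as its MOM acetal matches the ring A protecting groups for a single final acid deprotection.

Step 6
Reactants: 7 methyl 2-methoxy-4-(methoxymethoxy)benzoate
Product: 8 2-methoxy-4-(methoxymethoxy)benzoic acid
Conditions: LiOH, THF/MeOH/H2O, 40 °C; then 1 M HCl to pH 4, 0 °C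
Reagents that add atoms: lithium hydroxide, [Li+].[OH-]
Why: Saponification of the methyl ester under conditions that leave the aryl MOM ether intact.

Step 7
Reactants: 5 2-{[(tert-butyldimethylsilyl)oxy]methyl}-6-iodo-3,5-bis(methoxymethoxy)phenol; 8 2-methoxy-4-(methoxymethoxy)benzoic acid
Product: 9 2-{[(tert-butyldimethylsilyl)oxy]methyl}-6-iodo-3,5-bis(methoxymethoxy)phenyl 2-methoxy-4-(methoxymethoxy)benzoate
Conditions: EDC·HCl, DMAP (1 equiv), CH2Cl2, rt
Reagents that add atoms: none
Why: Steglich esterification (carbodiimide activation with DMAP acyl transfer) tolerates the hindered phenol and builds the O1–C2 bond at the ester oxidation level.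

Step 8
Reactants: 9 2-{[(tert-butyldimethylsilyl)oxy]methyl}-6-iodo-3,5-bis(methoxymethoxy)phenyl 2-methoxy-4-(methoxymethoxy)benzoate
Product: 10 tert-butyl{[3-iodo-2-({1-[2-methoxy-4-(methoxymethoxy)phenyl]ethenyl}oxy)-4,6-bis(methoxymethoxy)phenyl]methoxy}dimethylsilane
Conditions: Cp2Ti(μ-Cl)(μ-CH2)AlMe2 (Tebbe reagent, 1.5 equiv), pyridine, THF/toluene, −40 to 0 °C; aq NaOH work-up; Et3N-deactivated silica
Reagents that add atoms: Tebbe reagent Cp2Ti(μ-Cl)(μ-CH2)AlMe2, C[Al-]1(C)C[Ti](C2C=CC=C2)(C2C=CC=C2)[Cl+]1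
Why: Tebbe methylenation of the aryl ester through an oxatitanacyclobutane gives the aryl 1-arylvinyl ether, a conversion with direct precedent for aryl benzoates and compatible with aryl iodide, silyl ether and acetals.

Step 9
Reactants: 10 tert-butyl{[3-iodo-2-({1-[2-methoxy-4-(methoxymethoxy)phenyl]ethenyl}oxy)-4,6-bis(methoxymethoxy)phenyl]methoxy}dimethylsilane
Product: 11 [3-iodo-2-({1-[2-methoxy-4-(methoxymethoxy)phenyl]ethenyl}oxy)-4,6-bis(methoxymethoxy)phenyl]methanol
Conditions: Bu4NF, THF, 0 °C; basic work-up, no chromatography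
Reagents that add atoms: none
Why: Fluoride desilylation under basic conditions frees the benzylic alcohol, which is carried on crude because acid would add the hydroxyl across the neighbouring enol ether.

Step 10
Reactants: 11 [3-iodo-2-({1-[2-methoxy-4-(methoxymethoxy)phenyl]ethenyl}oxy)-4,6-bis(methoxymethoxy)phenyl]methanol
Product: 12 3-iodo-2-({1-[2-methoxy-4-(methoxymethoxy)phenyl]ethenyl}oxy)-4,6-bis(methoxymethoxy)benzaldehyde
Conditions: MnO2 (activated, excess), CH2Cl2, rt
Reagents that add atoms: none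
Why: MnO2 oxidation of the electron-rich benzylic alcohol restores the aldehyde under neutral conditions that spare the enol ether.

Step 11
Reactants: 13 (S)-3-bromo-2-methylpropan-1-ol
Product: 14 tert-butyl{[(2S)-3-bromo-2-methylpropyl]oxy}dimethylsilane
Conditions: TBSCl, imidazole, CH2Cl2, rt
Reagents that add atoms: tert-butyldimethylsilyl chloride, CC(C)(C)[Si](C)(C)Cl
Why: Silylation of the primary alcohol protects the future C4'' hydroxyl of the chiral-pool building block that supplies C3''.

Step 12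
Reactants: 14 tert-butyl{[(2S)-3-bromo-2-methylpropyl]oxy}dimethylsilane
Product: 16 (3R)-4-[(tert-butyldimethylsilyl)oxy]-3-methylbutanoic acid, via Grignard reagent 15 (not isolated)
Conditions: Mg, THF, 50 °C; CO2, −20 °C to rt; 1 M HCl to pH 4, 0 °C
Reagents that add atoms: carbon dioxide, O=C=O
Why: Grignard carboxylation adds the carboxyl carbon without touching the methyl-bearing stereocentre, whose descriptor changes from S to R only through the priority rules.

Step 13
Reactants: 16 (3R)-4-[(tert-butyldimethylsilyl)oxy]-3-methylbutanoic acid; 17 (S)-4-benzyl-1,3-oxazolidin-2-one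
Product: 19 (4S)-4-benzyl-3-{(3R)-4-[(tert-butyldimethylsilyl)oxy]-3-methylbutanoyl}-1,3-oxazolidin-2-one, via mixed pivalic anhydride 18 (not isolated)
Conditions: PivCl, Et3N, THF, −20 °C; then 17, LiCl, rt
Reagents that add atoms: none
Why: N-acylation of the oxazolidinone through the mixed pivalic anhydride attaches the Evans auxiliary without any epimerisable intermediate.

Step 14
Reactants: 19 (4S)-4-benzyl-3-{(3R)-4-[(tert-butyldimethylsilyl)oxy]-3-methylbutanoyl}-1,3-oxazolidin-2-one; 20 1-bromo-3-methylbut-2-ene (prenyl bromide)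
Product: 22 (4S)-4-benzyl-3-[(2S)-2-{(2R)-1-[(tert-butyldimethylsilyl)oxy]propan-2-yl}-5-methylhex-4-enoyl]-1,3-oxazolidin-2-one, via sodium enolate 21 (not isolated)
Conditions: NaN(SiMe3)2, THF, −78 °C; then 20 (3 equiv), −78 to −40 °C
Reagents that add atoms: none
Why: Evans alkylation, in which the chelated sodium Z-enolate is prenylated on the face opposite the benzyl group, sets the new (2S) centre (C2'' of the target) under auxiliary control that overrides the adjacent methyl-bearing centre.

Step 15
Reactants: 22 (4S)-4-benzyl-3-[(2S)-2-{(2R)-1-[(tert-butyldimethylsilyl)oxy]propan-2-yl}-5-methylhex-4-enoyl]-1,3-oxazolidin-2-one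
Product: 23 (2S)-2-{(2R)-1-[(tert-butyldimethylsilyl)oxy]propan-2-yl}-5-methylhex-4-en-1-ol
Conditions: LiBH4, MeOH (1 equiv), Et2O, 0 °C
Reagents that add atoms: none
Why: Reductive cleavage of the imide with LiBH4 gives the primary alcohol and releases the auxiliary without epimerising the α-centre.

Step 16
Reactants: 23 (2S)-2-{(2R)-1-[(tert-butyldimethylsilyl)oxy]propan-2-yl}-5-methylhex-4-en-1-ol
Product: 24 tert-butyl{[(2R,3S)-3-(iodomethyl)-2,6-dimethylhept-5-en-1-yl]oxy}dimethylsilane
Conditions: I2, PPh3, imidazole, CH2Cl2, 0 °C to rt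
Reagents that add atoms: iodine, II
Why: Appel-type iodination converts the primary alcohol into the iodide by substitution at CH2, leaving both stereocentres untouched.

Step 17
Reactants: 24 tert-butyl{[(2R,3S)-3-(iodomethyl)-2,6-dimethylhept-5-en-1-yl]oxy}dimethylsilane; 12 3-iodo-2-({1-[2-methoxy-4-(methoxymethoxy)phenyl]ethenyl}oxy)-4,6-bis(methoxymethoxy)benzaldehyde
Product: 26 3-{(2R,3R)-4-[(tert-butyldimethylsilyl)oxy]-3-methyl-2-(3-methylbut-2-en-1-yl)butyl}-2-({1-[2-methoxy-4-(methoxymethoxy)phenyl]ethenyl}oxy)-4,6-bis(methoxymethoxy)benzaldehyde, via alkylzinc iodide 25 (not isolated)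
Conditions: Zn dust (activated with BrCH2CH2Br and Me3SiCl), LiCl, THF, 40 °C; then 12, Pd2(dba)3 (2.5 mol%), SPhos (10 mol%), THF/NMP, 45 °C
Reagents that add atoms: none
Why: Negishi sp3–sp2 cross-coupling (zinc insertion into the primary iodide, then zerovalent palladium with a bulky biarylphosphine) joins C1'' to C8 in the presence of the aldehyde without involving any stereocentre.

Step 18
Reactants: 26 3-{(2R,3R)-4-[(tert-butyldimethylsilyl)oxy]-3-methyl-2-(3-methylbut-2-en-1-yl)butyl}-2-({1-[2-methoxy-4-(methoxymethoxy)phenyl]ethenyl}oxy)-4,6-bis(methoxymethoxy)benzaldehyde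
Product: 27 (2S)-8-{(2R,3R)-4-[(tert-butyldimethylsilyl)oxy]-3-methyl-2-(3-methylbut-2-en-1-yl)butyl}-2-[2-methoxy-4-(methoxymethoxy)phenyl]-5,7-bis(methoxymethoxy)-2,3-dihydro-4H-chromen-4-one
Conditions: [Rh(cod)Cl]2 (2.5 mol%), DTBM-SEGPHOS (5.5 mol%; ligand antipode chosen for 2S), NaB[3,5-(CF3)2C6H3]4 (5 mol%), 1,4-dioxane (degassed), 60 °C, argon
Reagents that add atoms: none
Why: Proposed new method: cationic monovalent rhodium inserts into the formyl C–H bond of 26 to give an acyl rhodium hydride (trivalent rhodium) held beside the enol ether by the O1 oxygen, anti-Markovnikov migratory insertion of the C=CH2 unit then puts hydride on the aryl- and aryloxy-bearing carbon (future C2) and rhodium on the terminal CH2, and C–C reductive elimination from the seven-membered acyl–alkyl rhodacycle forms the C3–C4 bond and frees the catalyst. The closest known reaction type is the enantioselective rhodium–bisphosphine hydroacylation of 1,1-disubstituted alkenes tethered ortho to an aryl aldehyde (2-substituted allyl arenes and N-allyl heteroaryl aldehydes to six-membered ketones, 2-alkenylbenzaldehydes to indanones), and its use on an aryl 1-arylvinyl ether is the new element. Ring C closes in the 6-endo-trig mode. The only new stereocentre, C2, is set in the hydride insertion by the chiral pocket of the bisphosphine (catalyst control, the side-chain stereocentres being too remote to bias the alkene face). The step needs endo over exo regioselectivity, which the 1,1-disubstitution secures because Markovnikov insertion would give a tertiary benzylic alkyl rhodium whose reductive elimination to a quaternary 2-methylbenzofuranone centre is slow and reversible. It also needs chemoselectivity against decarbonylation and against the side-chain alkene, which the chelating ether oxygen, the two ortho oxygen substituents of the aldehyde and the remote trisubstituted nature of that alkene should provide.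

Step 19
Reactants: 27 (2S)-8-{(2R,3R)-4-[(tert-butyldimethylsilyl)oxy]-3-methyl-2-(3-methylbut-2-en-1-yl)butyl}-2-[2-methoxy-4-(methoxymethoxy)phenyl]-5,7-bis(methoxymethoxy)-2,3-dihydro-4H-chromen-4-one
Product: 28 (2S)-5,7-dihydroxy-2-(4-hydroxy-2-methoxyphenyl)-8-[(2R,3R)-4-hydroxy-3-methyl-2-(3-methylbut-2-en-1-yl)butyl]-2,3-dihydro-4H-chromen-4-one (CNP0081318.1)
Conditions: HCl (1.25 M in MeOH), 0 °C to rt, argon
Reagents that add atoms: none
Why: Acid methanolysis removes the three MOM acetals and the silyl ether in one operation, under mild conditions chosen to avoid ionisation of the benzylic C2–O bond (epimerisation) and solvolysis of the trisubstituted alkene.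

**Compound list**

1 | 2,4,6-trihydroxybenzaldehyde | O=Cc1c(O)cc(O)cc1O | starting material
2 | 2-hydroxy-4,6-bis(methoxymethoxy)benzaldehyde | O=Cc1c(O)cc(OCOC)cc1OCOC | intermediate
3 | 2-hydroxy-3-iodo-4,6-bis(methoxymethoxy)benzaldehyde | O=Cc1c(O)c(I)c(OCOC)cc1OCOC | intermediate
4 | 2-(hydroxymethyl)-6-iodo-3,5-bis(methoxymethoxy)phenol | OCc1c(O)c(I)c(OCOC)cc1OCOC | intermediate
5 | 2-{[(tert-butyldimethylsilyl)oxy]methyl}-6-iodo-3,5-bis(methoxymethoxy)phenol | CC(C)(C)[Si](C)(C)OCc1c(O)c(I)c(OCOC)cc1OCOC | intermediate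
6 | methyl 4-hydroxy-2-methoxybenzoate | COC(=O)c1ccc(O)cc1OC | starting material
7 | methyl 2-methoxy-4-(methoxymethoxy)benzoate | COC(=O)c1ccc(OCOC)cc1OC | intermediate
8 | 2-methoxy-4-(methoxymethoxy)benzoic acid | OC(=O)c1ccc(OCOC)cc1OC | intermediate
9 | 2-{[(tert-butyldimethylsilyl)oxy]methyl}-6-iodo-3,5-bis(methoxymethoxy)phenyl 2-methoxy-4-(methoxymethoxy)benzoate | COCOc1ccc(C(=O)Oc2c(CO[Si](C)(C)C(C)(C)C)c(OCOC)cc(OCOC)c2I)c(OC)c1 | intermediate
10 | tert-butyl{[3-iodo-2-({1-[2-methoxy-4-(methoxymethoxy)phenyl]ethenyl}oxy)-4,6-bis(methoxymethoxy)phenyl]methoxy}dimethylsilane | COCOc1ccc(C(=C)Oc2c(CO[Si](C)(C)C(C)(C)C)c(OCOC)cc(OCOC)c2I)c(OC)c1 | intermediate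
11 | [3-iodo-2-({1-[2-methoxy-4-(methoxymethoxy)phenyl]ethenyl}oxy)-4,6-bis(methoxymethoxy)phenyl]methanol | COCOc1ccc(C(=C)Oc2c(CO)c(OCOC)cc(OCOC)c2I)c(OC)c1 | intermediate
12 | 3-iodo-2-({1-[2-methoxy-4-(methoxymethoxy)phenyl]ethenyl}oxy)-4,6-bis(methoxymethoxy)benzaldehyde | COCOc1ccc(C(=C)Oc2c(C=O)c(OCOC)cc(OCOC)c2I)c(OC)c1 | intermediate
13 | (S)-3-bromo-2-methylpropan-1-ol | BrC[C@@H](C)CO | starting material
14 | tert-butyl{[(2S)-3-bromo-2-methylpropyl]oxy}dimethylsilane | BrC[C@@H](C)CO[Si](C)(C)C(C)(C)C | intermediate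
15 | {(2S)-3-[(tert-butyldimethylsilyl)oxy]-2-methylpropyl}magnesium bromide | Br[Mg]C[C@@H](C)CO[Si](C)(C)C(C)(C)C | intermediate
16 | (3R)-4-[(tert-butyldimethylsilyl)oxy]-3-methylbutanoic acid | OC(=O)C[C@@H](C)CO[Si](C)(C)C(C)(C)C | intermediate
17 | (S)-4-benzyl-1,3-oxazolidin-2-one | O=C1OC[C@H](Cc2ccccc2)N1 | starting material
18 | (3R)-4-[(tert-butyldimethylsilyl)oxy]-3-methylbutanoic pivalic anhydride | CC(C)(C)C(=O)OC(=O)C[C@@H](C)CO[Si](C)(C)C(C)(C)C | intermediate
19 | (4S)-4-benzyl-3-{(3R)-4-[(tert-butyldimethylsilyl)oxy]-3-methylbutanoyl}-1,3-oxazolidin-2-one | O=C1OC[C@H](Cc2ccccc2)N1C(=O)C[C@@H](C)CO[Si](C)(C)C(C)(C)C | intermediate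
20 | 1-bromo-3-methylbut-2-ene (prenyl bromide) | CC(C)=CCBr | starting material
21 | sodium (Z)-enolate of 19 | [Na+].[O-]/C(=C\[C@@H](C)CO[Si](C)(C)C(C)(C)C)N1[C@@H](Cc2ccccc2)COC1=O | intermediate
22 | (4S)-4-benzyl-3-[(2S)-2-{(2R)-1-[(tert-butyldimethylsilyl)oxy]propan-2-yl}-5-methylhex-4-enoyl]-1,3-oxazolidin-2-one | O=C1OC[C@H](Cc2ccccc2)N1C(=O)[C@@H](CC=C(C)C)[C@@H](C)CO[Si](C)(C)C(C)(C)C | intermediate
23 | (2S)-2-{(2R)-1-[(tert-butyldimethylsilyl)oxy]propan-2-yl}-5-methylhex-4-en-1-ol | OC[C@@H](CC=C(C)C)[C@@H](C)CO[Si](C)(C)C(C)(C)C | intermediate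
24 | tert-butyl{[(2R,3S)-3-(iodomethyl)-2,6-dimethylhept-5-en-1-yl]oxy}dimethylsilane | IC[C@@H](CC=C(C)C)[C@@H](C)CO[Si](C)(C)C(C)(C)C | intermediate
25 | {(2S)-2-{(2R)-1-[(tert-butyldimethylsilyl)oxy]propan-2-yl}-5-methylhex-4-en-1-yl}zinc iodide | I[Zn]C[C@@H](CC=C(C)C)[C@@H](C)CO[Si](C)(C)C(C)(C)C | intermediate
26 | 3-{(2R,3R)-4-[(tert-butyldimethylsilyl)oxy]-3-methyl-2-(3-methylbut-2-en-1-yl)butyl}-2-({1-[2-methoxy-4-(methoxymethoxy)phenyl]ethenyl}oxy)-4,6-bis(methoxymethoxy)benzaldehyde | COCOc1ccc(C(=C)Oc2c(C=O)c(OCOC)cc(OCOC)c2C[C@@H](CC=C(C)C)[C@@H](C)CO[Si](C)(C)C(C)(C)C)c(OC)c1 | intermediate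
27 | (2S)-8-{(2R,3R)-4-[(tert-butyldimethylsilyl)oxy]-3-methyl-2-(3-methylbut-2-en-1-yl)butyl}-2-[2-methoxy-4-(methoxymethoxy)phenyl]-5,7-bis(methoxymethoxy)-2,3-dihydro-4H-chromen-4-one | COc1cc(OCOC)ccc1[C@@H]1CC(=O)c2c(OCOC)cc(OCOC)c(C[C@@H](CC=C(C)C)[C@@H](C)CO[Si](C)(C)C(C)(C)C)c2O1 | intermediate
28 | (2S)-5,7-dihydroxy-2-(4-hydroxy-2-methoxyphenyl)-8-[(2R,3R)-4-hydroxy-3-methyl-2-(3-methylbut-2-en-1-yl)butyl]-2,3-dihydro-4H-chromen-4-one | COc1cc(O)ccc1[C@@H]1CC(=O)c2c(O)cc(O)c(C[C@@H](CC=C(C)C)[C@@H](C)CO)c2O1 | target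

**Summary**

Total steps: 19. Longest linear sequence: 11 steps (steps 1–4, 7–10, 17–19).

Steps most likely to fail:

1. Step 18 (key step). The acyl rhodium hydride may decarbonylate, Markovnikov insertion may divert material towards the five-membered ketone, or the hydride transfer may show poor facial selectivity. The fallback sets out from 26 and comes back at 27. It is a thiol-catalysed radical-chain hydroacylation, a known way to cyclise alkenals (tert-dodecanethiol, 1,1'-azobis(cyclohexanecarbonitrile), chlorobenzene, 110 °C). The aroyl radical adds 6-endo to the CH2 terminus, and the resulting benzylic radical takes hydrogen from the thiol without facial control. 27 should therefore form together with its C2 epimer, the (2R)-flavanone F1, a diastereomer that is removed by chromatography. F1 is recycled with DBU in toluene through the ring-opened 2'-hydroxychalcone F2, which recloses by oxa-Michael addition to the 27/F1 mixture.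

2. Step 17. Transmetalation and reductive elimination at the doubly ortho-substituted aryl iodide may be slow, so that protodezincation and β-hydride elimination of the alkyl palladium compete. The fallback sets out from 24 and 12 and comes back at 26. Iodine–lithium exchange on 24 (t-BuLi, Et2O, −78 °C) and capture with 9-methoxy-9-borabicyclo[3.3.1]nonane should give the lithium alkyl(methoxy)borate F3. B-alkyl Suzuki–Miyaura coupling of F3 with 12 (PdCl2(dppf), K3PO4, DMF/H2O, rt) then delivers 26.

3. Step 3. The electron-rich 2-hydroxybenzyl alcohol may ionise to an ortho-quinone methide and oligomerise during work-up or silylation. The fallback sets out from 3 and comes back at 12, masking the formyl group without changing its oxidation level. Condensation of 3 with N,N'-dimethylethane-1,2-diamine (MgSO4, CH2Cl2) gives the imidazolidine phenol F4. EDC/DMAP esterification with 8 gives the aminal ester F5, and Tebbe methylenation gives the aminal enol ether F6. Hydrolysis of the aminal on wet silica gel or in pH 5 acetate buffer then gives 12. Compounds 4, 5, 9, 10 and 11 are bypassed, and with them the free hydroxyl next to the enol ether.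

Further compounds
F1 | step 18 | (2R)-8-{(2R,3R)-4-[(tert-butyldimethylsilyl)oxy]-3-methyl-2-(3-methylbut-2-en-1-yl)butyl}-2-[2-methoxy-4-(methoxymethoxy)phenyl]-5,7-bis(methoxymethoxy)-2,3-dihydro-4H-chromen-4-one | COc1cc(OCOC)ccc1[C@H]1CC(=O)c2c(OCOC)cc(OCOC)c(C[C@@H](CC=C(C)C)[C@@H](C)CO[Si](C)(C)C(C)(C)C)c2O1
F2 | step 18 | (E)-1-[3-{(2R,3R)-4-[(tert-butyldimethylsilyl)oxy]-3-methyl-2-(3-methylbut-2-en-1-yl)butyl}-2-hydroxy-4,6-bis(methoxymethoxy)phenyl]-3-[2-methoxy-4-(methoxymethoxy)phenyl]prop-2-en-1-one | COc1cc(OCOC)ccc1/C=C/C(=O)c1c(OCOC)cc(OCOC)c(C[C@@H](CC=C(C)C)[C@@H](C)CO[Si](C)(C)C(C)(C)C)c1O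
F3 | step 17 | lithium 9-{(2S)-2-{(2R)-1-[(tert-butyldimethylsilyl)oxy]propan-2-yl}-5-methylhex-4-en-1-yl}-9-methoxy-9-boranuidabicyclo[3.3.1]nonane | [Li+].CO[B-]1(C[C@@H](CC=C(C)C)[C@@H](C)CO[Si](C)(C)C(C)(C)C)C2CCCC1CCC2
F4 | step 3 | 2-(1,3-dimethylimidazolidin-2-yl)-6-iodo-3,5-bis(methoxymethoxy)phenol | CN1CCN(C)C1c1c(O)c(I)c(OCOC)cc1OCOC
F5 | step 3 | 2-(1,3-dimethylimidazolidin-2-yl)-6-iodo-3,5-bis(methoxymethoxy)phenyl 2-methoxy-4-(methoxymethoxy)benzoate | COCOc1ccc(C(=O)Oc2c(C3N(C)CCN3C)c(OCOC)cc(OCOC)c2I)c(OC)c1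
F6 | step 3 | 2-[3-iodo-2-({1-[2-methoxy-4-(methoxymethoxy)phenyl]ethenyl}oxy)-4,6-bis(methoxymethoxy)phenyl]-1,3-dimethylimidazolidine | COCOc1ccc(C(=C)Oc2c(C3N(C)CCN3C)c(OCOC)cc(OCOC)c2I)c(OC)c1
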